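The ratio of target at the last reading to second substrate charged is 0.613 in theta, 0.715 in eta and 0.738 in beta, although the charge of second substrate is the same in each.

| flask | starting material | second substrate | free enzyme | remark | time |
|---|---|---|---|---|---|
| theta | 0.024 M | 0.0144 M | 2.1 µM | run made earlier |  |
| eta | 0.024 M | 0.0144 M | 3.8 µM | run made earlier |  |
| beta | 0.020 M | 0.0144 M | 4.8 µM | run made earlier |  |
| green | 0.024 M | 0.0144 M | 4.8 µM |  | 5.0 d |
| grey | 0.015 M | 0.0144 M | 2.5 µM |  | 5.0 d |

| run | time / d | target / % | starting material / % |
|---|---|---|---|
| theta | 0.250 | 4.5 | 95.1 |
| theta | 0.500 | 8.7 | 91.5 |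
| theta | 0.833 | 13.9 | 86.4 |
| theta | 1.25 | 19.3 | 80.8 |
| theta | 2.00 | 28.2 | 72.5 |
| theta | 4.00 | 36.8 | 63.8 |
| eta | 0.625 | 17.7 | 82.0 |
| eta | 1.25 | 31.9 | 68.3 |
| eta | 1.67 | 39.0 | 60.9 |
| eta | 2.50 | 43.0 | 57.0 |
| eta | 3.00 | 42.6 | 56.9 |
| eta | 4.00 | 42.9 | 57.3 |
| beta | 0.250 | 9.6 | 90.5 |
| beta | 0.500 | 19.3 | 81.1 |
| beta | 1.04 | 36.1 | 64.3 |
| beta | 1.67 | 49.0 | 51.2 |
| beta | 4.00 | 53.1 | 47.2 |

(scatter of a reading: 0.3 percentage points)

- the numbers in the tables scatter by 0.3 percentage points (one standard deviation)
- a reading or a percentage of target counts all its forms, free or not

- the flask that ends with the higher amount of target, in percent of the starting material charged, or "neither" when 2 percentage points or less lies between them (green / grey / neither)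
- final target, as a percentage of the starting material charged, in green
- final target, as a percentage of the starting material charged, in grey

1. **Main step.** Target and starting material together come back to about the charged starting material in the readings. At 1.25 d, ln of the remaining starting material is 1.79 times larger in eta than in theta, and the enzyme ratio is 1.81. So the pace is taken as [free enzyme] × [starting material], as charged. If one second substrate gives one target, second substrate is the limiting reagent, and the ceilings are 60.0% for green and 96.0% for grey.

2. **One loss added.** Define the lost share as the part of the charged second substrate that never appears as target: 38.7% in theta, 28.5% in eta and 26.2% in beta. Theta, the slower run, loses more than eta. Between these two, the lost share falls as enzyme rises, as one over enzyme to the power 0.514, close to 0.5.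

3. **The rule.** My reckoning scales each lost share by the square root of its pace over eta's pace. The mean gives the lost share at eta's pace, 28.1%.

4. **Green and grey.** Green then loses 25.0% and ends at 45.0%. Grey loses 43.8% and ends at 54.0%, which is higher than green.

5. **The forecast.** It names grey, with 46.3% for green and 49.7% for grey, on this ground: “That suggests a background loss of about 0.0021 M/d, independent of enzyme.” For grey, my figure is higher.

The flask gives 45.2% in green and 55.5% in grey, so grey ends higher.

    second substrate + loaded enzyme ⇌ second complex (K = 110 /M, k = 2.90 × 10⁵ /M/h)
    crystals ⇌ first product, rate k2*(cs2 - [first product]) while solid is left; crystals form when [first product] > cs2 (solubility = 6.50 mM, k = 1.30 /h)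
    starting material + free enzyme ⇌ first complex (K = 24.0 /M, k = 2.00 × 10⁵ /M/h)
    2 second substrate → self-condensation product (k = 1.20 /M/h)
    second substrate + target ⇌ idle adduct, settled at all times (K = 35.0 /M)
    second complex → free enzyme + target (k = 4300 /h)
    first complex ⇌ loaded enzyme + first product (K = 0.0350 M, k = 240 /h)

Read back from these results, the lost share is 24.6% in green against the reckoned 25.0%, and 42.2% in grey against 43.8%. The neighbouring flask is green with 0.060 M of starting material. Its pace gives a lost share of 15.8%, and so target at 20.2%. The simulated neighbour ends at 19.8%, with 0% of its second substrate left.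

The numbers in the tables stem from a simulated flask for substances that don't exist, and the scatter is random.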